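## Retrosynthetic overview
1. Gravicycle comes from the trimethyl ether (12) by triple aryl-O-demethylation. The saturated C14 chain comes from chemoselective diimide reduction of an (E)-allylic alcohol (11), which keeps the benzylic C–O bond intact.
2. **Key disconnection (bold step):** the C1–C2 bond of the chain, at the (R)-carbinol. The 22-membered meta,para-cyclophane ring and the stereocentre form together in one step. An (E)-alkenylzinc, made in situ from a terminal alkyne by hydroboration and B→Zn exchange, adds intramolecularly to the aryl aldehyde under catalysis by (+)-DAIB (Oppolzer–Radinov-type macrocyclisation).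
3. The alkynal (10) comes from a B-alkyl Suzuki coupling of a TIPS-alkyne-bearing alkyl-9-BBN with the diaryl-ether aryl bromide (8). Compound 8 comes from a Chan–Lam coupling of syringaldehyde with 3-bromo-5-methoxyphenylboronic acid.
4. Ring order: both arenes are commercial, and the diaryl ether is formed intermolecularly, so the macrocycle is the only ring built and it is closed last.

Assumptions (one line each):
- All starting materials are commercial.
- (+)-DAIB gives the (R)-carbinol by analogy with (−)-DAIB/Et2Zn/PhCHO, which gives the (S)-alcohol.
- The target SMILES is (R) at C–OH (CIP priorities O > aryl > chain).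

## Route

**Step 1**
Reactants: 1 (11-bromo-1-undecene), 2 (lithium acetylide–ethylenediamine complex)
Product: 3 (tridec-12-en-1-yne, HC≡C(CH2)9CH=CH2)
Conditions: DMSO, rt, 12 h
Reagents that add atoms: 2, [Li+].[C-]#C.NCCN (supplies the C2 alkyne unit)
Why: SN2 alkylation of acetylide at a primary bromide, with the terminal alkene untouched. No stereocentre is formed.

**Step 2**
Reactants: 3, 4 (chlorotriisopropylsilane)
Product: 5 (triisopropyl(tridec-12-en-1-yn-1-yl)silane)
Conditions: n-BuLi, THF, −78 °C; then TIPSCl, −78 °C → rt
Reagents that add atoms: 4, CC(C)[Si](Cl)(C(C)C)C(C)C (TIPS group stays on the alkyne)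
Why: Lithiation of the terminal alkyne followed by silylation. The TIPS group keeps the alkyne from reacting with 9-BBN in Step 4 and survives aqueous-base Suzuki conditions.

**Step 3**
Reactants: 6 (syringaldehyde), 7 ((3-bromo-5-methoxyphenyl)boronic acid)
Product: 8 (4-(3-bromo-5-methoxyphenoxy)-3,5-dimethoxybenzaldehyde)
Conditions: Cu(OAc)2 (2 equiv), pyridine/Et3N, 4 Å MS, CH2Cl2, air, rt
Reagents that add atoms: none (7 is a reactant)
Why: Chan–Lam O-arylation, which is known to work on 2,6-disubstituted phenols (as in thyroxine syntheses). The Ar–Br and the aldehyde are untouched, and no stereocentre is formed.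

**Step 4**
Reactants: 5, 8
Product: 9 (4-[3-methoxy-5-(13-TIPS-tridec-12-yn-1-yl)phenoxy]-3,5-dimethoxybenzaldehyde)
Conditions: (i) 9-BBN-H (0.95 equiv), THF, rt, 4 h; (ii) 8, PdCl2(dppf) (5 mol%), K3PO4 (aq), THF/DMF, 60 °C
Reagents that add atoms: none (9-BBN, B1C2CCCC1CCC2, is lost as borate)
Why: 9-BBN hydroborates the terminal alkene selectively over the hindered TIPS-alkyne; B-alkyl Suzuki–Miyaura coupling then installs ArA–(CH2)11–C≡C–TIPS. Using a slight deficiency of 9-BBN-H avoids reducing the aldehyde.

**Step 5**
Reactants: 9
Product: 10 (4-[3-methoxy-5-(tridec-12-yn-1-yl)phenoxy]-3,5-dimethoxybenzaldehyde)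
Conditions: TBAF (1.5 equiv), THF, 0 °C → rt, 2 h
Reagents that add atoms: none
Why: Fluoride desilylation of the alkynyl–Si bond. The aldehyde has no α-hydrogens, so it tolerates the mild base.

**Step 6**
Reactants: 10
Product: 11 ((R,E)-macrocyclic allylic alcohol: 22-membered ring, trimethyl ether)
Conditions: (i) Cy2BH (1.1 equiv), toluene, 0 °C → rt, 1 h; (ii) Et2Zn (2.5 equiv), −78 → 0 °C; (iii) the alkenylzinc–aldehyde solution added by syringe pump over 10 h to (+)-DAIB (10 mol%) in toluene at 0 °C (final ~2 mM); NH4Cl quench
Reagents that add atoms: none (only H is added at the alkyne; boron and zinc are lost)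
Why: Proposed new method: the closest known reaction is Oppolzer–Radinov macrocyclisation of ω-alkynals to (E)-allylic alcohols (for example the muscone synthesis) together with DAIB-catalysed addition of (E)-alkenylzincs to aromatic aldehydes. The mechanism is syn-hydroboration of the terminal alkyne to an (E)-alkenyl-BCy2, then B→Zn exchange to an (E)-alkenyl-ZnEt. The zinc reagent adds through the Zn/DAIB-aminoalkoxide Noyori-type bimetallic transition state, which delivers one aldehyde face. High dilution favours ring closure over oligomerisation, and (+)-DAIB is expected to give the (R)-carbinol. Here the substrate is an electron-rich aryl aldehyde in a meta,para-cyclophane, which has not been demonstrated.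

**Step 7**
Reactants: 11
Product: 12 ((R)-saturated macrocycle, trimethyl ether)
Conditions: 2-nitrobenzenesulfonylhydrazide (NBSH, 8 equiv), Et3N (16 equiv), CH2Cl2, 23 °C, 24 h
Reagents that add atoms: none (net H2)
Why: NBSH gives diimide, which reduces the E-disubstituted C=C by syn H2 transfer without hydrogenolysing the allylic/benzylic C–O bond, as Pd/H2 would. The stereocentre is not touched and the aryl rings are inert.

**Step 8**
Reactants: 12
Product: 13 (Gravicycle)
Conditions: NaSEt (10 equiv), DMF, 140 °C, 6 h; then 1 M HCl workup
Reagents that add atoms: none (the methyls leave as EtSMe)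
Why: SN2 demethylation of the three aryl methyl ethers by thiolate. This avoids BBr3, which could ionise or brominate the electron-rich secondary benzylic alcohol. The diaryl ether and the non-epimerisable benzylic stereocentre are unaffected under basic conditions.

## Compound list
1 | 11-bromo-1-undecene | BrCCCCCCCCCC=C | starting material
2 | lithium acetylide–ethylenediamine complex | [Li+].[C-]#C.NCCN | starting material (reagent)
3 | tridec-12-en-1-yne | C#CCCCCCCCCCC=C | intermediate
4 | chlorotriisopropylsilane | CC(C)[Si](Cl)(C(C)C)C(C)C | starting material (reagent)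
5 | triisopropyl(tridec-12-en-1-yn-1-yl)silane | CC(C)[Si](C(C)C)(C(C)C)C#CCCCCCCCCCC=C | intermediate
6 | syringaldehyde (4-hydroxy-3,5-dimethoxybenzaldehyde) | O=Cc1cc(OC)c(O)c(OC)c1 | starting material
7 | (3-bromo-5-methoxyphenyl)boronic acid | COc1cc(Br)cc(B(O)O)c1 | starting material
8 | 4-(3-bromo-5-methoxyphenoxy)-3,5-dimethoxybenzaldehyde | COc1cc(Br)cc(Oc2c(OC)cc(C=O)cc2OC)c1 | intermediate
9 | TIPS-alkyne aldehyde (Suzuki product) | COc1cc(CCCCCCCCCCCC#C[Si](C(C)C)(C(C)C)C(C)C)cc(Oc2c(OC)cc(C=O)cc2OC)c1 | intermediate
10 | terminal alkyne aldehyde | COc1cc(CCCCCCCCCCCC#C)cc(Oc2c(OC)cc(C=O)cc2OC)c1 | intermediate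
11 | (R,E)-macrocyclic allylic alcohol, trimethyl ether | COc1cc2cc(c1)Oc1c(OC)cc(cc1OC)[C@H](O)/C=C/CCCCCCCCCCC2 | intermediate
12 | (R)-saturated macrocycle, trimethyl ether | COc1cc2cc(c1)Oc1c(OC)cc(cc1OC)[C@H](O)CCCCCCCCCCCCC2 | intermediate
13 | Gravicycle | Oc1cc2cc(c1)Oc1c(O)cc(cc1O)[C@H](O)CCCCCCCCCCCCC2 | target

## Totals
- Total steps: 8 (the one-pot hydroboration/coupling in Step 4 and the three-operation macrocyclisation in Step 6 each count as one).
- Longest linear sequence: 7 steps (1 → 3 → 5 → 9 → 10 → 11 → 12 → 13, starting from 11-bromo-1-undecene).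

## Three steps most likely to fail
1. **Step 6 (enantioselective macrocyclisation).** Cy2BH may reduce the aldehyde, the ee may be eroded in the 22-membered ring, or oligomers may form.
   Fallback: close the ring without asymmetric induction by an intramolecular Nozaki–Hiyama–Kishi reaction of a vinyl iodide (from 10) with the aldehyde, racemic. Then oxidise the allylic alcohol to the enone, hydrogenate the C=C, and set the (R)-centre by Noyori transfer hydrogenation of the macrocyclic aryl ketone with RuCl[(R,R)-TsDPEN](p-cymene) and HCO2H/Et3N.
2. **Step 8 (triple demethylation).** Forcing thiolate conditions may give incomplete demethylation or decomposition.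
   Fallback: rebuild the route with benzyl-protected arenes, using 3,5-bis(benzyloxy)-4-hydroxybenzaldehyde and (3-benzyloxy-5-bromophenyl)boronic acid. After diimide reduction, neutral H2/Pd(OH)2 then removes all protecting groups.
3. **Step 4 (hydroboration/B-alkyl Suzuki with a free aldehyde).** The aldehyde may be reduced or the coupling may stall.
   Fallback: reverse the order of bond formation. Couple the alkylborane to 3,5-dibromoanisole first, then do Miyaura borylation of the remaining Ar–Br and the Chan–Lam coupling with syringaldehyde, so the aldehyde never meets the alkylborane.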